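The constants set two things against each other: the coupling of open intermediate with second intermediate has an equilibrium constant that grows with heat, and the dissolved target has a ceiling, its solubility.

    starting material → open intermediate (k1 = 0.53 s⁻¹, Ea1 = 63.0 kJ mol⁻¹)
    partner → second intermediate (k2 = 0.34 s⁻¹, Ea2 = 69.0 kJ mol⁻¹)
    open intermediate + second intermediate ⇌ target (K3 = 3.0 M⁻¹, k3 = 0.38 M⁻¹ s⁻¹, Ea3 = 44.0 kJ mol⁻¹, ΔH3 = 34.0 kJ mol⁻¹)
    2 second intermediate → homo product (k4 = 0.033 M⁻¹ s⁻¹, Ea4 = 50.0 kJ mol⁻¹)
    crystals ⇌ target, rate k5*(cs5 - [target]) while solid is left; crystals form when [target] > cs5 (cs5 = 0.19 M, k5 = 1.3 s⁻¹)
    (constants at 0 °C)

in all of them: starting material 0.40 M; partner 2.50 equiv; time 50 s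

|  | remark | temperature |
|---|---|---|
| gamma | at 0 °C until 40 s, from then on at 60 °C |  |
| delta |  | 60 °C |
| theta |  | 0 °C |
| zeta |  | 30 °C |

- what is said of target includes crystals
- for a step with 2 of a species take k times the square, and two of it per event
- crystals is a solid; its amount is given per volume of the solution
- at 0 °C the constants are as listed, elsewhere as the activation energies and enthalpies make them

* which flask leads in amount of target, in percent of the starting material charged ("all alike" within 1.5 percentage points) (gamma / delta / theta / zeta / all alike)
* how much target is there at the end, in percent of the starting material charged: gamma
* how much target is there at the end, in percent of the starting material charged: delta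
* how much target is there at the end, in percent of the starting material charged: theta
* how much target is there at the end, in percent of the starting material charged: zeta

1. I wrote A for the charge of starting material, J for the concentration of second intermediate, K for the coupling's equilibrium constant and c for the solubility. If the coupling is near equilibrium and the charge stands as open intermediate and target with its crystals, crystals exist just when J stands above a holding level (my name for it), J* = c/(K(A − c)), 0.302 M at the cold temperature and 0.0203 M at the hot one. It is the crossing where control passes between solid and solution. Above J*, target counted with its crystals is a fraction 1 − c/(KJA) of the charge; below it, KJ/(1 + KJ).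

2. My first way to theta used a floor for J. The partner gives 1.00 M of second intermediate, and if homo product alone acts on it for the whole time, J falls to 0.233 M. This is below J*, so the lower formula gives 41.1%.

3. My second way took theta to end near the crossing itself, where the solution is just saturated and no solid stands. That gives 47.5%.

4. The two parted, so I did the subtraction. The first way books 0.767 M of second intermediate to homo product and leaves 0.233 M free, which sums to the whole of 1.00 M and leaves nothing for target, though target holds 0.19 M at the crossing. The first way was the one that cheated, so I kept the second.

5. For gamma I ran the floor through both stages. By this reckoning the cold hold leaves 0.275 M. Heating raises the homo constant to 1.74 M⁻¹ s⁻¹, which brings the floor to 0.0260 M at the end. This floor stands above the hot J*, so crystals should remain in gamma, and my lower mark for its target was 58.9%.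

6. Delta and zeta I simply placed at the crossing mark, as a guess. My choice was gamma.

7. The forecast also chose gamma, with 75% for gamma, 52% for delta, 49% for theta and 48% for zeta. Its ground for gamma was that the late heating “drives the endothermic coupling hard, with too little time left for homo coupling to undo it”. Its gamma figure stands above my lower mark, which was a rough estimate.

8. The simulation gave gamma in the lead: gamma 74.9%, delta 53.7%, theta 47.0%, zeta 49.2%.

9. At the end theta held J = 0.269 M, below its J*, with crystals at 0%. Gamma held 0.0388 M, above its hot J*, with crystals at 28.2%. The neighbouring flask is theta with 0.68 M of starting material, and there J* comes to 0.129 M. Its reading of J, 0.295 M, stands above that level, so the upper formula applies and gives 68.5%. That flask gave 71.9% of target, with crystals at 44.2%.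

Its constants belong to no real substance; what happens was integrated by code.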